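**Strategy.** The cyclopentane (C16–C7–C6–C5–C4) is first built as a cyclohexane that also contains C8, the carbon that ends as the exocyclic C8=C19 methylene carbon on C7. A Diels–Alder reaction of a 2-silyloxytriene with methacrolein sets C4 and C16; alkoxyallylboration and ring-closing metathesis add ring A and the citronellol-derived chain. In the key step a semipinacol 1,2-shift moves the ring-fusion carbon C16 from C8 to C7 of the cis-fused bicyclic hydroxy mesylate: the six-membered ring contracts to the cyclopentane, C7 is set with inversion, and C8 is expelled as an acetyl group, the handle for enol triflation and Nozaki–Hiyama–Kishi closure of the eleven-membered ring.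

Key step: step 13

Numbering: locants C1–C20 are those of the target (trinervitane numbering): C1=C15 (C17 methyl on C15), C2 and C3 (carbinols), C4 (quaternary, C18 methyl), C5, C6, C7, C8 (=C19H2), C9 (OAc), C10, C11, C12 (C20 methyl), C13, C14, C16 (ring-fusion CH). β is the face of ring B (later the cyclopentane) that carries H-16 and the C18 methyl; α is the face that carries the C16–C15 and C4–C3 bonds.

Assumption: the (S)-configured oxazaborolidinium catalyst of step 3 is taken to expose the Cα-Re face of s-trans methacrolein; if the sense is the reverse, its enantiomer is used and nothing else changes.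

Step 1
Reactants: 1 methacrolein; 2 3-(triphenylphosphoranylidene)butan-2-one
Product: 3 (3E)-3,5-dimethylhexa-3,5-dien-2-one
Conditions: PhMe, BHT (cat.), 80 °C, sealed vessel
Reagents that add atoms: none
Why: Wittig olefination with a stabilised α-methyl acyl ylide should give the (E)-trisubstituted enone, with the acyl group trans to the isopropenyl group as the later diene requires; no stereocenter is formed.

Step 2
Reactants: 3 (3E)-3,5-dimethylhexa-3,5-dien-2-one
Product: 4 tert-butyl{[(3E)-3,5-dimethylhexa-1,3,5-trien-2-yl]oxy}dimethylsilane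
Conditions: TBSOTf, Et3N, CH2Cl2, −78 → 0 °C
Reagents that add atoms: tert-butyldimethylsilyl triflate CC(C)(C)[Si](C)(C)OS(=O)(=O)C(F)(F)F
Why: Soft enolisation and O-silylation of the methyl ketone (its only enolisable side) gives the 2-silyloxy diene; no stereocenter is formed.

Step 3
Reactants: 4 tert-butyl{[(3E)-3,5-dimethylhexa-1,3,5-trien-2-yl]oxy}dimethylsilane; 1 methacrolein
Product: 5 (1S,2R)-4-[(tert-butyldimethylsilyl)oxy]-1,3-dimethyl-2-(prop-1-en-2-yl)cyclohex-3-ene-1-carbaldehyde
Conditions: protonated (S)-o-tolyl-oxazaborolidine (CBS type, NTf2 counter-ion, 15 mol%), CH2Cl2, −78 °C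
Reagents that add atoms: none
Why: Catalytic enantioselective Diels–Alder reaction in which the silyloxy group (para director) and the C16 substituent (ortho director) both send the nucleophilic CH2 terminus to the β-carbon of methacrolein, the formyl-endo transition state places CHO cis to the isopropenyl group, and the chiral Lewis acid shields one face of the bound enal, so that the quaternary C4 and C16 are set together.

Step 4
Reactants: 6 (S)-citronellyl bromide
Product: 7 (4S)-6-bromo-1,1-dimethoxy-4-methylhexane
Conditions: O3, CH2Cl2/MeOH, −78 °C; Me2S; then TsOH (cat.), MeOH, 4 Å MS, rt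
Reagents that add atoms: methanol CO
Why: Ozonolysis cleaves the only alkene and the aldehyde is trapped as its dimethyl acetal by acid-catalysed acetalisation; the primary bromide and the C12 stereocenter are not touched.

Step 5
Reactants: 7 (4S)-6-bromo-1,1-dimethoxy-4-methylhexane; 8 propargyl alcohol
Product: 10 (5R)-8,8-dimethoxy-5-methyl-2-methylideneoctan-1-ol, via Grignard reagent 9 (not isolated)
Conditions: 7, Mg, THF, 45 °C; 8 pre-treated with i-PrMgCl (1 equiv), THF, 0 °C; then 9, CuI (10 mol%), −10 °C → rt; aq. NH4Cl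
Reagents that add atoms: none
Why: Copper-catalysed anti-carbomagnesiation of the propargyl alkoxide places the alkyl group on the internal alkyne carbon through a five-membered magnesium chelate and gives the 2-substituted allyl alcohol on protonation; no stereocenter is formed.

Step 6
Reactants: 10 (5R)-8,8-dimethoxy-5-methyl-2-methylideneoctan-1-ol
Product: 11 (4R)-1,1-dimethoxy-7-[(methoxymethoxy)methyl]-4-methyloct-7-ene
Conditions: MOMCl, i-Pr2NEt, CH2Cl2, 0 °C → rt
Reagents that add atoms: chloromethyl methyl ether COCCl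
Why: O-alkylation of the primary allylic alcohol (MOM ether formation) provides the allyl ether needed for α-lithiation.

Step 7
Reactants: 11 (4R)-1,1-dimethoxy-7-[(methoxymethoxy)methyl]-4-methyloct-7-ene; 5 (1S,2R)-4-[(tert-butyldimethylsilyl)oxy]-1,3-dimethyl-2-(prop-1-en-2-yl)cyclohex-3-ene-1-carbaldehyde
Product: 14 C3-hydroxy C2-OMOM seco adduct, via lithiated allyl ether 12 (not isolated), via alkoxyallylborane 13 (not isolated)
Conditions: 11, s-BuLi, THF, −78 °C; (−)-Ipc2BOMe, −78 °C; BF3·OEt2; then 5, −78 → −20 °C; HOCH2CH2NH2 work-up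
Reagents that add atoms: none
Why: Asymmetric γ-alkoxyallylboration (Brown allylation): the borane with OMOM cis to CH2B adds through a chair Zimmerman–Traxler transition state to give the syn (threo) 2-OMOM/3-OH pair, and the isopinocampheyl groups derived from (+)-α-pinene direct attack to the Si face of the formyl group, which is also the Felkin–Anh face of the C4 quaternary centre, so C3 and C2 should arise in the target configuration.

Step 8
Reactants: 14 C3-hydroxy C2-OMOM seco adduct
Product: 15 C2,C3-bis-OMOM seco silyl enol ether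
Conditions: MOMCl, i-Pr2NEt, Bu4NI (cat.), CH2Cl2, 40 °C
Reagents that add atoms: chloromethyl methyl ether COCCl
Why: MOM ether formation on the hindered C3 hydroxyl leaves only the ring B hydroxyl groups free for the later sulfonylation.

Step 9
Reactants: 15 C2,C3-bis-OMOM seco silyl enol ether
Product: 17 monocyclic 8β-hydroxy 7-ketone, via silyloxy ketone 16 (not isolated)
Conditions: mCPBA, NaHCO3, CH2Cl2, −40 °C; then Bu4NF/AcOH (1:1), THF, 0 °C
Reagents that add atoms: 3-chloroperbenzoic acid OOC(=O)c1cccc(Cl)c1
Why: Rubottom oxidation of the tetrasubstituted silyl enol ether, by far the most electron-rich alkene, with oxygen expected mainly anti to the pseudoaxial isopropenyl group on C16 (8β-oxygen) and 1,4-silyl shift to the α-silyloxy ketone, which buffered fluoride unmasks; the C8 configuration is of no consequence because C8 becomes a carbonyl carbon in step 13.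

Step 10
Reactants: 17 monocyclic 8β-hydroxy 7-ketone
Product: 18 cis-fused bicyclic α-ketol
Conditions: second-generation Grubbs catalyst RuCl2(=CHPh)(PCy3)(H2IMes) (10 mol%), PhMe, 80 °C, argon sparge
Reagents that add atoms: none
Why: Ring-closing metathesis of the two 1,1-disubstituted alkenes, held cis on C16 and C4, closes six-membered ring A as the tetrasubstituted C1=C15 alkene with loss of ethylene; no stereocenter is formed.

Step 11
Reactants: 18 cis-fused bicyclic α-ketol
Product: 19 bicyclic 7α,8β-diol
Conditions: NaBH4, MeOH, −20 °C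
Reagents that add atoms: none
Why: Hydride reduction of the ketone, in which the small hydride should attack C7 from the convex β face of the cis-fused bicycle (anti to the ring A bond at C16), giving the 7α-alcohol whichever C8 epimer is present.

Step 12
Reactants: 19 bicyclic 7α,8β-diol
Product: 20 bicyclic 7α-mesylate
Conditions: MsCl, Et3N, CH2Cl2, −20 °C
Reagents that add atoms: methanesulfonyl chloride CS(=O)(=O)Cl
Why: Selective sulfonylation, since the secondary C7 hydroxyl reacts with the sulfene from MsCl and Et3N while the tertiary C8 hydroxyl does not.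

Step 13
Reactants: 20 bicyclic 7α-mesylate
Product: 22 7α-acetyl cis-hydrindane, via aluminium alkoxide 21 (not isolated)
Conditions: Et3Al (3 equiv), CH2Cl2, −78 → 0 °C; aq. KNaC4H4O6 (potassium sodium tartrate)
Reagents that add atoms: none
Why: Et3Al deprotonates the tertiary C8 hydroxyl (ethane is lost) to give the diethylaluminium alkoxide 21, and as the aluminium-activated mesylate leaves from C7 the antiperiplanar C8–C16 ring bond migrates to C7 while the alkoxide oxygen becomes the acetyl carbonyl (semipinacol 1,2-shift). The closest known reaction type is the organoaluminium-promoted pinacol-type rearrangement of β-mesyloxy alcohols and, more generally, the ring contraction of cyclohexane-1,2-diol monosulfonates to acylcyclopentanes, here in its decalin-to-hydrindane form. The cyclopentane C16–C7–C6–C5–C4 closes by a suprafacial 1,2-alkyl shift that is an intramolecular SN2 displacement at C7, so the six-membered ring C16–C8–C7–C6–C5–C4 loses C8 and ring A is unchanged. C7 is the only new stereocenter: it is formed with inversion, so the 7α-mesylate (cis to the C16–C15 bond) gives the 7α-acetyl group with H-7 β, while C16 migrates with retention and C4 is untouched. The step needs ring-bond migration in preference to methyl migration, epoxide closure and elimination; this is secured by the chair of ring B in which C15 and the mesylate are both equatorial, where only the C8–C16 bond is antiperiplanar to C7–OMs, by the high migratory aptitude of the allylic secondary C16, and by the covalent Al–O bond, which keeps the oxygen from attacking C7.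

Step 14
Reactants: 22 7α-acetyl cis-hydrindane
Product: 24 enol triflate, via potassium enolate 23 (not isolated)
Conditions: KN(SiMe3)2, THF, −78 °C; then PhNTf2, −78 → −20 °C
Reagents that add atoms: N-phenylbis(trifluoromethanesulfonimide) O=S(=O)(N(c1ccccc1)S(=O)(=O)C(F)(F)F)C(F)(F)F
Why: Kinetic deprotonation of the methyl ketone at the unhindered methyl group (C19) and O-triflation of the enolate (enol triflate formation) should give the 2-propenyl triflate without touching the C7 stereocenter.

Step 15
Reactants: 24 enol triflate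
Product: 25 triflate aldehyde
Conditions: PPTS, acetone/H2O (10:1), 45 °C
Reagents that add atoms: water O
Why: Acid-catalysed acetal hydrolysis frees the C9 aldehyde, the dimethyl acetal being far more labile than the MOM ethers and the enol triflate.

Step 16
Reactants: 25 triflate aldehyde
Product: 27 (9R)-9-hydroxy-2,3-bis(methoxymethoxy)trinervita-1(15),8(19)-diene, via alkenylchromium species 26 (not isolated)
Conditions: CrCl2 (8 equiv), NiCl2 (5 mol%), DMSO/THF, rt, 2 mM, slow addition
Reagents that add atoms: none
Why: Intramolecular Nozaki–Hiyama–Kishi reaction, in which nickel-catalysed activation of the alkenyl triflate, transmetalation to chromium and addition to the aldehyde at high dilution close the eleven-membered ring with the C8=C19 methylene already in place; C9 is set under macrocyclic control, the aldehyde being expected to add through the conformer with its chain on the outer rim to give the (9R)-alcohol.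

Step 17
Reactants: 27 (9R)-9-hydroxy-2,3-bis(methoxymethoxy)trinervita-1(15),8(19)-diene
Product: 28 (9R)-9-acetoxy-2,3-bis(methoxymethoxy)trinervita-1(15),8(19)-diene
Conditions: Ac2O, pyridine, DMAP (cat.), CH2Cl2, 0 °C
Reagents that add atoms: acetic anhydride CC(=O)OC(C)=O
Why: DMAP-catalysed O-acylation of the only free hydroxyl group installs the C9 acetate with retention.

Step 18
Reactants: 28 (9R)-9-acetoxy-2,3-bis(methoxymethoxy)trinervita-1(15),8(19)-diene
Product: 29 (2R,3R,4S,7R,9R,12R,16S)-9-acetoxytrinervita-1(15),8(19)-diene-2,3-diol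
Conditions: Me2BBr, CH2Cl2, −78 °C; then aq. NaHCO3/THF
Reagents that add atoms: none
Why: Lewis acid cleavage of both MOM ethers (attack at the acetal carbon, hydrolysis of the bromomethyl ethers on work-up) should release the 2,3-diol under conditions that leave the allylic acetate and both alkenes intact.

**Compound list**

1 | methacrolein (2-methylprop-2-enal) | C=C(C)C=O | starting material
2 | 3-(triphenylphosphoranylidene)butan-2-one | CC(=O)C(C)=P(c1ccccc1)(c1ccccc1)c1ccccc1 | starting material
3 | (3E)-3,5-dimethylhexa-3,5-dien-2-one | CC(=O)/C(C)=C/C(C)=C | intermediate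
4 | tert-butyl{[(3E)-3,5-dimethylhexa-1,3,5-trien-2-yl]oxy}dimethylsilane | C=C(O[Si](C)(C)C(C)(C)C)/C(C)=C/C(C)=C | intermediate
5 | (1S,2R)-4-[(tert-butyldimethylsilyl)oxy]-1,3-dimethyl-2-(prop-1-en-2-yl)cyclohex-3-ene-1-carbaldehyde (CHO cis to isopropenyl) | C=C(C)[C@@H]1C(C)=C(O[Si](C)(C)C(C)(C)C)CC[C@]1(C)C=O | intermediate
6 | (S)-citronellyl bromide, (6S)-8-bromo-2,6-dimethyloct-2-ene | CC(C)=CCC[C@H](C)CCBr | starting material
7 | (4S)-6-bromo-1,1-dimethoxy-4-methylhexane | COC(OC)CC[C@H](C)CCBr | intermediate
8 | propargyl alcohol (prop-2-yn-1-ol) | C#CCO | starting material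
9 | Grignard reagent, [(3S)-6,6-dimethoxy-3-methylhexyl]magnesium bromide | COC(OC)CC[C@H](C)CC[Mg]Br | intermediate
10 | (5R)-8,8-dimethoxy-5-methyl-2-methylideneoctan-1-ol | COC(OC)CC[C@H](C)CCC(=C)CO | intermediate
11 | (4R)-1,1-dimethoxy-7-[(methoxymethoxy)methyl]-4-methyloct-7-ene | COC(OC)CC[C@H](C)CCC(=C)COCOC | intermediate
12 | lithiated allyl ether: 11 lithiated at the OCH carbon (delocalised alkoxyallyl anion) | COCOC([Li])C(=C)CC[C@@H](C)CCC(OC)OC | intermediate
13 | alkoxyallylborane: (Ipc)2B–CH2–C(R)=CH–OMOM with OMOM cis to CH2B; Ipc = (1R,2S,3R,5R)-isopinocampheyl; R = (3R)-6,6-dimethoxy-3-methylhexyl | COCO/C=C(\CB([C@@H]1C[C@@H]2C[C@@H](C2(C)C)[C@H]1C)[C@@H]1C[C@@H]2C[C@@H](C2(C)C)[C@H]1C)CC[C@@H](C)CCC(OC)OC | intermediate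
14 | C3-hydroxy C2-OMOM seco adduct: cyclohexene of 5 whose C4 carries C3H(OH)–C2H(OMOM)–C1(=CH2)–C14H2–C13H2–C12H(CH3)–C11H2–C10H2–C9H(OMe)2; 2-OMOM/3-OH syn; C2, C3, C4, C12 and C16 as in 29 | COC(OC)CC[C@H](C)CCC(=C)[C@@H](OCOC)[C@H](O)[C@@]1(C)CCC(O[Si](C)(C)C(C)(C)C)=C(C)[C@H]1C(C)=C | intermediate
15 | C2,C3-bis-OMOM seco silyl enol ether (3-O-MOM ether of 14) | COC(OC)CC[C@H](C)CCC(=C)[C@@H](OCOC)[C@H](OCOC)[C@@]1(C)CCC(O[Si](C)(C)C(C)(C)C)=C(C)[C@H]1C(C)=C | intermediate
16 | silyloxy ketone: 15 with ring B as C7 ketone and 8β-OTBS (C19 methyl α) | COC(OC)CC[C@H](C)CCC(=C)[C@@H](OCOC)[C@H](OCOC)[C@@]1(C)CCC(=O)[C@](C)(O[Si](C)(C)C(C)(C)C)[C@H]1C(C)=C | intermediate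
17 | monocyclic 8β-hydroxy 7-ketone (α-ketol; isopropenyl on C16, C1=CH2 side chain on C4) | COC(OC)CC[C@H](C)CCC(=C)[C@@H](OCOC)[C@H](OCOC)[C@@]1(C)CCC(=O)[C@](C)(O)[C@H]1C(C)=C | intermediate
18 | cis-fused bicyclic α-ketol: ring A closed (C1=C15 tetrasubstituted, 2,3-bis-OMOM), ring B six-membered with C7=O and 8β-OH; H-16 and C18 methyl β | COC(OC)CC[C@H](C)CCC1=C(C)[C@@H]2[C@@](C)(O)C(=O)CC[C@]2(C)[C@@H](OCOC)[C@@H]1OCOC | intermediate
19 | bicyclic 7α,8β-diol (trans-diol in ring B) | COC(OC)CC[C@H](C)CCC1=C(C)[C@@H]2[C@@](C)(O)[C@H](O)CC[C@]2(C)[C@@H](OCOC)[C@@H]1OCOC | intermediate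
20 | bicyclic 7α-mesylate (8β-OH free) | COC(OC)CC[C@H](C)CCC1=C(C)[C@@H]2[C@@](C)(O)[C@H](OS(C)(=O)=O)CC[C@]2(C)[C@@H](OCOC)[C@@H]1OCOC | intermediate
21 | aluminium alkoxide: diethylaluminium 8β-alkoxide of 20 | COC(OC)CC[C@H](C)CCC1=C(C)[C@@H]2[C@@](C)(O[Al](CC)CC)[C@H](OS(C)(=O)=O)CC[C@]2(C)[C@@H](OCOC)[C@@H]1OCOC | intermediate
22 | 7α-acetyl cis-hydrindane (cyclopentane C16–C7–C6–C5–C4; H-7 β; ring A and chain as in 18) | COC(OC)CC[C@H](C)CCC1=C(C)[C@@H]2[C@H](C(C)=O)CC[C@]2(C)[C@@H](OCOC)[C@@H]1OCOC | intermediate
23 | potassium enolate of 22 (C8(OK)=C19H2) | COC(OC)CC[C@H](C)CCC1=C(C)[C@@H]2[C@H](C(=C)[O-])CC[C@]2(C)[C@@H](OCOC)[C@@H]1OCOC.[K+] | intermediate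
24 | enol triflate (C8(OTf)=C19H2 on C7; C9 dimethyl acetal) | COC(OC)CC[C@H](C)CCC1=C(C)[C@@H]2[C@H](C(=C)OS(=O)(=O)C(F)(F)F)CC[C@]2(C)[C@@H](OCOC)[C@@H]1OCOC | intermediate
25 | triflate aldehyde (C9H=O) | O=CCC[C@H](C)CCC1=C(C)[C@@H]2[C@H](C(=C)OS(=O)(=O)C(F)(F)F)CC[C@]2(C)[C@@H](OCOC)[C@@H]1OCOC | intermediate
26 | alkenylchromium species (CrCl2 unit on C8 of 25) | O=CCC[C@H](C)CCC1=C(C)[C@@H]2[C@H](C(=C)[Cr](Cl)Cl)CC[C@]2(C)[C@@H](OCOC)[C@@H]1OCOC | intermediate
27 | (9R)-9-hydroxy-2,3-bis(methoxymethoxy)trinervita-1(15),8(19)-diene | C=C1[C@H](O)CC[C@H](C)CCC2=C(C)[C@@H]3[C@H]1CC[C@]3(C)[C@@H](OCOC)[C@@H]2OCOC | intermediate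
28 | (9R)-9-acetoxy-2,3-bis(methoxymethoxy)trinervita-1(15),8(19)-diene | C=C1[C@H](OC(C)=O)CC[C@H](C)CCC2=C(C)[C@@H]3[C@H]1CC[C@]3(C)[C@@H](OCOC)[C@@H]2OCOC | intermediate
29 | (2R,3R,4S,7R,9R,12R,16S)-9-acetoxytrinervita-1(15),8(19)-diene-2,3-diol | C=C1[C@H](OC(C)=O)CC[C@H](C)CCC2=C(C)[C@@H]3[C@H]1CC[C@]3(C)[C@@H](O)[C@@H]2O | target

**Step count and risks**

Total step count: 18. Longest linear sequence: 15 steps (steps 1–3 followed by steps 7–18; the branch of steps 4–6 followed by steps 7–18 is equally long).

Steps most likely to fail: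

Step 13. Ring B may not populate the conformer in which the C7 mesylate is antiperiplanar to the C8–C16 bond, so that closure of the C8 oxygen onto C7, elimination of the mesylate or attack of the aluminium reagent on the dimethyl acetal outruns the 1,2-shift. The fallback sets out from 20 and comes back at 22. Compound 20 is closed on purpose with KOt-Bu in THF to the 7β,8β-epoxide F1 (SN2 at C7 by the 8β-alkoxide). LiBr·HMPA (catalytic) in benzene at 80 °C should then open F1 with bromide at the secondary C7 with inversion, giving the lithium salt of the 7α-bromo-8β-ol F2. Its all-equatorial chair should contract by the same shift of C16 from C8 to C7, a second inversion at C7, to give 22.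

Step 16. The addition of the alkenylchromium species to the C9 aldehyde may show poor facial selectivity and deliver the C9 epimer. The fallback sets out from 25 and comes back at 28. The (9S)-9-hydroxy epimer F3, separated from 27, is esterified with inversion by a Mitsunobu reaction (AcOH, PPh3, DIAD, PhMe, 0 °C), which should give acetate 28 directly and makes step 17 unnecessary for this material.

Step 3. The strongly acidic catalyst may protodesilylate diene 4, and enantiofacial control may erode with this hindered trisubstituted diene. The fallback sets out from 4 and 1 and comes back at 14. The cycloaddition is run without chiral catalyst (PhMe, 60 °C, or Yb(OTf)3, CH2Cl2, 0 °C) to give the racemate, that is 5 together with its (1R,2S)-enantiomer F4. The racemate is taken through step 7, where reagent 13 is matched with 5 and mismatched with F4. Adduct 14 is then separated by chromatography from the diastereomeric adduct F5 that arises from F4.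

Further compounds
F1 | step 13 | 7β,8β-epoxide of the bicyclic core (from 20) | COC(OC)CC[C@H](C)CCC1=C(C)[C@@H]2[C@@]3(C)O[C@H]3CC[C@]2(C)[C@@H](OCOC)[C@@H]1OCOC
F2 | step 13 | lithium salt of the bicyclic 7α-bromo-8β-ol | COC(OC)CC[C@H](C)CCC1=C(C)[C@@H]2[C@@](C)(O[Li])[C@H](Br)CC[C@]2(C)[C@@H](OCOC)[C@@H]1OCOC
F3 | step 16 | (9S)-9-hydroxy-2,3-bis(methoxymethoxy)trinervita-1(15),8(19)-diene | C=C1[C@@H](O)CC[C@H](C)CCC2=C(C)[C@@H]3[C@H]1CC[C@]3(C)[C@@H](OCOC)[C@@H]2OCOC
F4 | step 3 | (1R,2S)-4-[(tert-butyldimethylsilyl)oxy]-1,3-dimethyl-2-(prop-1-en-2-yl)cyclohex-3-ene-1-carbaldehyde (enantiomer of 5) | C=C(C)[C@H]1C(C)=C(O[Si](C)(C)C(C)(C)C)CC[C@@]1(C)C=O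
F5 | step 3 | diastereomer of 14 derived from F4 (C4 and C16 inverted; C2, C3 and C12 as in 14) | COC(OC)CC[C@H](C)CCC(=C)[C@@H](OCOC)[C@H](O)[C@]1(C)CCC(O[Si](C)(C)C(C)(C)C)=C(C)[C@@H]1C(C)=C
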